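**Retrosynthetic overview**

1. The last step removes two MOM ethers. The bis-MOM flavanone is cut at C8a–O1 and C4–C4a of ring C into a 3-methoxy-6-lavandulyl aryne (ring A) and an (S)-β-silyloxy ester carrying ring B.
2. Enabling feature: the ring-fusion bond C4a–C8a of ring A lies next to the C5 methoxy group, so an aryne across C4a≡C8a takes up O1 at C8a and the acyl carbon C4 at C4a in one operation. The O1–C2–C3–C4 unit of ring C is an intact aldol (β-hydroxy ester) unit.
3. Aryne precursor: an ortho-silylaryl triflate made from 3-bromo-5-methoxyphenol by two directed ortho-metalations around an N-isopropyl carbamate and a Negishi coupling with (S)-lavandulyl iodide (Evans deconjugative alkylation).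
4. β-Silyloxy ester: paeonol, MOM ether, Claisen condensation, Noyori transfer hydrogenation (sets C2), TMS ether.
5. Ring order: rings A and B are bought as benzenes; ring C is the only ring formed, in the key step, and its last bond is C4–C4a.

Key step: step 16

Remark: 3-bromo-5-methoxyphenol, paeonol, (S)-4-benzyl-2-oxazolidinone, 3-methylbut-2-enoyl chloride and prenyl bromide are taken as commercial. Ring positions are given in chromanone numbering (O1, C2, C3, C4, C4a, C5–C8, C8a).

**Route**

Step 1
Reactants: 1 (4S)-4-benzyl-1,3-oxazolidin-2-one; 2 3-methylbut-2-enoyl chloride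
Product: 4 (4S)-4-benzyl-3-(3-methylbut-2-enoyl)-1,3-oxazolidin-2-one, via lithiated oxazolidinone 3 (not isolated)
Conditions: n-BuLi, THF, −78 °C; then 2, −78 → 0 °C
Reagents that add atoms: none
Why: N-acylation of the lithiated Evans oxazolidinone with an acid chloride is standard imide formation, and no stereocentre is made.

Step 2
Reactants: 4 (4S)-4-benzyl-3-(3-methylbut-2-enoyl)-1,3-oxazolidin-2-one; 5 1-bromo-3-methylbut-2-ene (prenyl bromide)
Product: 7 (4S)-4-benzyl-3-[(2S)-5-methyl-2-(prop-1-en-2-yl)hex-4-enoyl]-1,3-oxazolidin-2-one, via sodium dienolate 6 (not isolated)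
Conditions: NaHMDS, THF, −78 °C; then 5, −78 → −30 °C
Reagents that add atoms: none
Why: Evans asymmetric alkylation in its deconjugative form: NaHMDS should remove a γ-proton of the s-cis enoyl imide to give the chelated Z(O)-dienolate 6, which is alkylated at the α-carbon (SN2 on the primary allylic bromide) from the face opposite the C4 benzyl group, setting the (2S) centre and unveiling the isopropenyl group.

Step 3
Reactants: 7 (4S)-4-benzyl-3-[(2S)-5-methyl-2-(prop-1-en-2-yl)hex-4-enoyl]-1,3-oxazolidin-2-one
Product: 8 (2S)-5-methyl-2-(prop-1-en-2-yl)hex-4-en-1-ol ((S)-lavandulol)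
Conditions: LiBH4, MeOH (1 equiv), Et2O, 0 °C
Reagents that add atoms: none
Why: Reductive cleavage of the N-acyl oxazolidinone with LiBH4 should give the primary alcohol and return the auxiliary, leaving both alkenes and the no longer enolisable stereocentre untouched.

Step 4
Reactants: 8 (2S)-5-methyl-2-(prop-1-en-2-yl)hex-4-en-1-ol
Product: 9 (3S)-3-(iodomethyl)-2,6-dimethylhepta-1,5-diene ((S)-lavandulyl iodide)
Conditions: I2, PPh3, imidazole, CH2Cl2, 0 → 23 °C
Reagents that add atoms: iodine, II
Why: Appel-type iodination displaces the activated primary oxygen by iodide (SN2 at CH2), so the adjacent stereocentre is not involved.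

Step 5
Reactants: 10 3-bromo-5-methoxyphenol
Product: 11 1-bromo-3-methoxy-5-(methoxymethoxy)benzene
Conditions: MOMCl, i-Pr2NEt, CH2Cl2, 0 → 23 °C
Reagents that add atoms: chloromethyl methyl ether, COCCl
Why: O-alkylation of the phenol with MOMCl (Williamson-type etherification) installs a base-stable, ortho-directing protecting group for the future C7 oxygen.

Step 6
Reactants: 11 1-bromo-3-methoxy-5-(methoxymethoxy)benzene
Product: 12 3-methoxy-5-(methoxymethoxy)phenol
Conditions: Pd2(dba)3 (cat.), t-BuXPhos (cat.), KOH, 1,4-dioxane/H2O, 100 °C; then aq. NaH2PO4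
Reagents that add atoms: potassium hydroxide, [K+].[OH-]
Why: Palladium-catalysed hydroxylation of the aryl bromide with hydroxide (C–O cross-coupling with a bulky biaryl phosphine) should give the phenol, the aryl MOM ether being stable to base.

Step 7
Reactants: 12 3-methoxy-5-(methoxymethoxy)phenol
Product: 13 3-methoxy-5-(methoxymethoxy)phenyl N-(propan-2-yl)carbamate
Conditions: i-PrNCO, Et3N (cat.), CH2Cl2, 23 °C
Reagents that add atoms: 2-isocyanatopropane, CC(C)N=C=O
Why: Amine-catalysed addition of the phenol to the isocyanate gives the N-isopropyl carbamate, the strongest ortho-directing group on the ring and one that is later removed under mild base.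

Step 8
Reactants: 13 3-methoxy-5-(methoxymethoxy)phenyl N-(propan-2-yl)carbamate
Product: 16 2-iodo-5-methoxy-3-(methoxymethoxy)phenyl N-(propan-2-yl)carbamate, via N-silyl carbamate 14 (not isolated), via aryllithium 15 (not isolated)
Conditions: TMSOTf, TMEDA, Et2O, 0 → 23 °C; n-BuLi, TMEDA, −78 °C; I2, THF, −78 → 0 °C; aq. Na2S2O3/NaHCO3
Reagents that add atoms: iodine, II
Why: Directed ortho-metalation of the in situ N-silylated carbamate should occur at the ring position flanked by the two strongest directing groups (carbamate and OMOM) rather than between carbamate and methoxy, and iodine quench gives the aryl iodide, the N–Si bond being hydrolysed on work-up.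

Step 9
Reactants: 9 (3S)-3-(iodomethyl)-2,6-dimethylhepta-1,5-diene; 16 2-iodo-5-methoxy-3-(methoxymethoxy)phenyl N-(propan-2-yl)carbamate
Product: 18 5-methoxy-3-(methoxymethoxy)-2-[(2R)-5-methyl-2-(prop-1-en-2-yl)hex-4-en-1-yl]phenyl N-(propan-2-yl)carbamate, via alkylzinc iodide 17 (not isolated)
Conditions: Zn dust (activated with 1,2-dibromoethane/TMSCl), LiCl, THF, 40 °C; then 16, Pd(OAc)2 (cat.), CPhos (cat.), THF, 23 → 45 °C
Reagents that add atoms: none
Why: Negishi coupling: LiCl-promoted zinc insertion into the primary iodide gives the alkylzinc iodide 17, which tolerates the carbamate N–H and should couple with the hindered aryl iodide under a palladium/biarylphosphine catalyst whose fast reductive elimination outruns β-hydride elimination, the stereocentre β to zinc not being touched.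

Step 10
Reactants: 18 5-methoxy-3-(methoxymethoxy)-2-[(2R)-5-methyl-2-(prop-1-en-2-yl)hex-4-en-1-yl]phenyl N-(propan-2-yl)carbamate
Product: 21 3-methoxy-5-(methoxymethoxy)-6-[(2R)-5-methyl-2-(prop-1-en-2-yl)hex-4-en-1-yl]-2-(trimethylsilyl)phenyl N-(propan-2-yl)carbamate, via N-silyl carbamate 19 (not isolated), via aryllithium 20 (not isolated)
Conditions: TMSOTf, TMEDA, Et2O, 0 → 23 °C; n-BuLi, TMEDA, −78 °C; TMSCl, −78 → 23 °C; aq. NaHCO3
Reagents that add atoms: chlorotrimethylsilane, C[Si](C)(C)Cl
Why: A second directed ortho-metalation should take the only remaining position ortho to the carbamate, which is further activated by the adjacent methoxy group, and silylation with TMSCl places silicon on the future C4a.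

Step 11
Reactants: 21 3-methoxy-5-(methoxymethoxy)-6-[(2R)-5-methyl-2-(prop-1-en-2-yl)hex-4-en-1-yl]-2-(trimethylsilyl)phenyl N-(propan-2-yl)carbamate
Product: 23 3-methoxy-5-(methoxymethoxy)-6-[(2R)-5-methyl-2-(prop-1-en-2-yl)hex-4-en-1-yl]-2-(trimethylsilyl)phenyl trifluoromethanesulfonate, via silylphenol 22 (not isolated)
Conditions: DBU, Et2NH, MeCN, 40 °C; then PhNTf2, 23 → 40 °C
Reagents that add atoms: N-phenylbis(trifluoromethanesulfonimide), O=S(=O)(N(c1ccccc1)S(=O)(=O)C(F)(F)F)C(F)(F)F
Why: The N–H carbamate should be cleaved by E1cB fragmentation to the phenoxide and isopropyl isocyanate (trapped by Et2NH as a urea), and the phenoxide is triflated in the same flask to give the ortho-silylaryl triflate aryne precursor without isolating the electron-rich silylphenol.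

Step 12
Reactants: 24 1-(2-hydroxy-4-methoxyphenyl)ethan-1-one (paeonol)
Product: 25 1-[4-methoxy-2-(methoxymethoxy)phenyl]ethan-1-one
Conditions: MOMCl, i-Pr2NEt, CH2Cl2, 0 → 40 °C
Reagents that add atoms: chloromethyl methyl ether, COCCl
Why: MOM protection of the hydrogen-bonded phenol of paeonol (Williamson-type etherification) masks the future C2′ hydroxyl.

Step 13
Reactants: 25 1-[4-methoxy-2-(methoxymethoxy)phenyl]ethan-1-one
Product: 26 methyl 3-[4-methoxy-2-(methoxymethoxy)phenyl]-3-oxopropanoate
Conditions: NaH, (MeO)2CO, THF, 65 °C; then AcOH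
Reagents that add atoms: dimethyl carbonate, COC(=O)OC
Why: Crossed Claisen condensation of the methyl ketone enolate with dimethyl carbonate is driven to completion by deprotonation of the β-keto ester formed.

Step 14
Reactants: 26 methyl 3-[4-methoxy-2-(methoxymethoxy)phenyl]-3-oxopropanoate
Product: 27 methyl (3S)-3-hydroxy-3-[4-methoxy-2-(methoxymethoxy)phenyl]propanoate
Conditions: RuCl[(S,S)-TsDPEN](p-cymene) (cat.), HCO2H/Et3N (5:2), DMF, 30 °C
Reagents that add atoms: none
Why: Noyori asymmetric transfer hydrogenation of the aryl ketone: the (S,S)-TsDPEN catalyst should deliver hydride through its CH/π-organised outer-sphere transition state to give the (S)-benzylic alcohol (the sense found for aryl alkyl ketones), which becomes C2 of the target.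

Step 15
Reactants: 27 methyl (3S)-3-hydroxy-3-[4-methoxy-2-(methoxymethoxy)phenyl]propanoate
Product: 28 methyl (3S)-3-[4-methoxy-2-(methoxymethoxy)phenyl]-3-[(trimethylsilyl)oxy]propanoate
Conditions: TMSCl, imidazole, CH2Cl2, 0 °C; filtration through basic alumina
Reagents that add atoms: chlorotrimethylsilane, C[Si](C)(C)Cl
Why: Silylation of the secondary alcohol gives a fluoride-labile latent alkoxide and removes the only O–H proton from the key step.

Step 16
Reactants: 23 3-methoxy-5-(methoxymethoxy)-6-[(2R)-5-methyl-2-(prop-1-en-2-yl)hex-4-en-1-yl]-2-(trimethylsilyl)phenyl trifluoromethanesulfonate; 28 methyl (3S)-3-[4-methoxy-2-(methoxymethoxy)phenyl]-3-[(trimethylsilyl)oxy]propanoate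
Product: 32 (2S)-5-methoxy-2-[4-methoxy-2-(methoxymethoxy)phenyl]-7-(methoxymethoxy)-8-[(2R)-5-methyl-2-(prop-1-en-2-yl)hex-4-en-1-yl]-2,3-dihydro-4H-chromen-4-one, via aryne 29 (not isolated), via ammonium alkoxide 30 (not isolated), via aryl anion 31 (not isolated)
Conditions: TBAT (Bu4N[Ph3SiF2], 1.5 equiv) added in portions to 28 and 23 (1.3 equiv), THF, −20 → 23 °C; pH 7 phosphate buffer
Reagents that add atoms: none
Why: Proposed new method: fluoride converts 23 into the aryne 29 (triple bond C4a≡C8a) and unmasks 28 as the alkoxide 30, which adds to C8a to give the aryl anion 31 at C4a; this anion attacks the ester carbonyl at the end of the O1–C2–C3–C4 tether, forming the C4–C4a bond and expelling methoxide, which desilylates the next molecule of 28 so that neither free base nor a proton source builds up. The closest known reaction type is the fluoride-mediated annulation of arynes with salicylate esters to xanthones (O-arylation, then acyl capture of the aryl anion), extended here from a phenoxide to an aliphatic β-alkoxy ester. Ring C is closed by 6-exo-trig attack of the C4a carbanion on the ester C=O. No new stereocentre is formed, since C2 arrives from 27 with its C–O bond untouched and the side-chain centre is remote. The selectivity needed is regiochemical (O at C8a, acyl at C4a) and is secured by the C5 methoxy group next to the triple bond, whose inductive effect makes the distal aryne carbon the electrophilic one and places the developing negative charge ortho to oxygen, outweighing the modest steric bias of the C8 CH2 group and the weak opposing effect of the C7 OMOM group. Low temperature and the absence of accumulated base are relied on to suppress retro-aldol cleavage or β-elimination of 30 and ring opening of the flavanone.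

Step 17
Reactants: 32 (2S)-5-methoxy-2-[4-methoxy-2-(methoxymethoxy)phenyl]-7-(methoxymethoxy)-8-[(2R)-5-methyl-2-(prop-1-en-2-yl)hex-4-en-1-yl]-2,3-dihydro-4H-chromen-4-one
Product: 33 (2S)-7-hydroxy-2-(2-hydroxy-4-methoxyphenyl)-5-methoxy-8-[(2R)-5-methyl-2-(prop-1-en-2-yl)hex-4-en-1-yl]-2,3-dihydro-4H-chromen-4-one (CNP0201936.1)
Conditions: HCl (2 M aq.), MeOH, 23 → 40 °C
Reagents that add atoms: none
Why: Acid-catalysed methanolysis of the two aryl MOM acetals should release both phenols under conditions mild enough to leave the flavanone, its C2 centre and the two alkenes intact, giving the target.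

**Compound list**

1 | (4S)-4-benzyl-1,3-oxazolidin-2-one | O=C1N[C@@H](Cc2ccccc2)CO1 | starting material
2 | 3-methylbut-2-enoyl chloride | CC(C)=CC(=O)Cl | starting material
3 | lithium salt of 1 (not isolated) | [Li+].O=C1[N-][C@@H](Cc2ccccc2)CO1 | intermediate
4 | (4S)-4-benzyl-3-(3-methylbut-2-enoyl)-1,3-oxazolidin-2-one | CC(C)=CC(=O)N1[C@@H](Cc2ccccc2)COC1=O | intermediate
5 | 1-bromo-3-methylbut-2-ene (prenyl bromide) | CC(C)=CCBr | starting material
6 | sodium Z(O)-dienolate of 4 (not isolated) | [Na+].[O-]/C(=C\C(C)=C)N1[C@@H](Cc2ccccc2)COC1=O | intermediate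
7 | (4S)-4-benzyl-3-[(2S)-5-methyl-2-(prop-1-en-2-yl)hex-4-enoyl]-1,3-oxazolidin-2-one | C=C(C)[C@H](CC=C(C)C)C(=O)N1[C@@H](Cc2ccccc2)COC1=O | intermediate
8 | (2S)-5-methyl-2-(prop-1-en-2-yl)hex-4-en-1-ol ((S)-lavandulol) | C=C(C)[C@H](CC=C(C)C)CO | intermediate
9 | (3S)-3-(iodomethyl)-2,6-dimethylhepta-1,5-diene | C=C(C)[C@H](CC=C(C)C)CI | intermediate
10 | 3-bromo-5-methoxyphenol | COc1cc(O)cc(Br)c1 | starting material
11 | 1-bromo-3-methoxy-5-(methoxymethoxy)benzene | COCOc1cc(OC)cc(Br)c1 | intermediate
12 | 3-methoxy-5-(methoxymethoxy)phenol | COCOc1cc(OC)cc(O)c1 | intermediate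
13 | 3-methoxy-5-(methoxymethoxy)phenyl N-(propan-2-yl)carbamate | COCOc1cc(OC)cc(OC(=O)NC(C)C)c1 | intermediate
14 | N-trimethylsilyl derivative of 13 (not isolated) | COCOc1cc(OC)cc(OC(=O)N(C(C)C)[Si](C)(C)C)c1 | intermediate
15 | aryllithium from 14, lithium between carbamate and OMOM (not isolated) | COCOc1cc(OC)cc(OC(=O)N(C(C)C)[Si](C)(C)C)c1[Li] | intermediate
16 | 2-iodo-5-methoxy-3-(methoxymethoxy)phenyl N-(propan-2-yl)carbamate | COCOc1cc(OC)cc(OC(=O)NC(C)C)c1I | intermediate
17 | [(2S)-5-methyl-2-(prop-1-en-2-yl)hex-4-en-1-yl]zinc iodide (not isolated) | C=C(C)[C@H](CC=C(C)C)C[Zn]I | intermediate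
18 | 5-methoxy-3-(methoxymethoxy)-2-[(2R)-5-methyl-2-(prop-1-en-2-yl)hex-4-en-1-yl]phenyl N-(propan-2-yl)carbamate | C=C(C)[C@H](CC=C(C)C)Cc1c(OCOC)cc(OC)cc1OC(=O)NC(C)C | intermediate
19 | N-trimethylsilyl derivative of 18 (not isolated) | C=C(C)[C@H](CC=C(C)C)Cc1c(OCOC)cc(OC)cc1OC(=O)N(C(C)C)[Si](C)(C)C | intermediate
20 | aryllithium from 19, lithium between carbamate and methoxy (not isolated) | C=C(C)[C@H](CC=C(C)C)Cc1c(OCOC)cc(OC)c([Li])c1OC(=O)N(C(C)C)[Si](C)(C)C | intermediate
21 | 3-methoxy-5-(methoxymethoxy)-6-[(2R)-5-methyl-2-(prop-1-en-2-yl)hex-4-en-1-yl]-2-(trimethylsilyl)phenyl N-(propan-2-yl)carbamate | C=C(C)[C@H](CC=C(C)C)Cc1c(OCOC)cc(OC)c([Si](C)(C)C)c1OC(=O)NC(C)C | intermediate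
22 | 3-methoxy-5-(methoxymethoxy)-6-[(2R)-5-methyl-2-(prop-1-en-2-yl)hex-4-en-1-yl]-2-(trimethylsilyl)phenol (not isolated) | C=C(C)[C@H](CC=C(C)C)Cc1c(OCOC)cc(OC)c([Si](C)(C)C)c1O | intermediate
23 | 3-methoxy-5-(methoxymethoxy)-6-[(2R)-5-methyl-2-(prop-1-en-2-yl)hex-4-en-1-yl]-2-(trimethylsilyl)phenyl trifluoromethanesulfonate | C=C(C)[C@H](CC=C(C)C)Cc1c(OCOC)cc(OC)c([Si](C)(C)C)c1OS(=O)(=O)C(F)(F)F | intermediate
24 | 1-(2-hydroxy-4-methoxyphenyl)ethan-1-one (paeonol) | CC(=O)c1ccc(OC)cc1O | starting material
25 | 1-[4-methoxy-2-(methoxymethoxy)phenyl]ethan-1-one | CC(=O)c1ccc(OC)cc1OCOC | intermediate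
26 | methyl 3-[4-methoxy-2-(methoxymethoxy)phenyl]-3-oxopropanoate | COC(=O)CC(=O)c1ccc(OC)cc1OCOC | intermediate
27 | methyl (3S)-3-hydroxy-3-[4-methoxy-2-(methoxymethoxy)phenyl]propanoate | O[C@H](c1ccc(OC)cc1OCOC)CC(=O)OC | intermediate
28 | methyl (3S)-3-[4-methoxy-2-(methoxymethoxy)phenyl]-3-[(trimethylsilyl)oxy]propanoate | C[Si](C)(C)O[C@H](c1ccc(OC)cc1OCOC)CC(=O)OC | intermediate
29 | 3-methoxy-5-(methoxymethoxy)-6-[(2R)-5-methyl-2-(prop-1-en-2-yl)hex-4-en-1-yl]benzyne, triple bond between the future C4a and C8a (not isolated) | C=C(C)[C@H](CC=C(C)C)CC1=C(OCOC)C=C(OC)C#C1 | intermediate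
30 | tetrabutylammonium alkoxide of 27 (not isolated) | CCCC[N+](CCCC)(CCCC)CCCC.[O-][C@H](c1ccc(OC)cc1OCOC)CC(=O)OC | intermediate
31 | tetrabutylammonium salt of the O-arylated aryl anion, carbanion at the future C4a (not isolated) | CCCC[N+](CCCC)(CCCC)CCCC.C=C(C)[C@H](CC=C(C)C)Cc1c(OCOC)cc(OC)[c-]c1O[C@H](c1ccc(OC)cc1OCOC)CC(=O)OC | intermediate
32 | (2S)-5-methoxy-2-[4-methoxy-2-(methoxymethoxy)phenyl]-7-(methoxymethoxy)-8-[(2R)-5-methyl-2-(prop-1-en-2-yl)hex-4-en-1-yl]-2,3-dihydro-4H-chromen-4-one | C=C(C)[C@H](CC=C(C)C)Cc1c(OCOC)cc(OC)c2c1O[C@H](c1ccc(OC)cc1OCOC)CC2=O | intermediate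
33 | (2S)-7-hydroxy-2-(2-hydroxy-4-methoxyphenyl)-5-methoxy-8-[(2R)-5-methyl-2-(prop-1-en-2-yl)hex-4-en-1-yl]-2,3-dihydro-4H-chromen-4-one | C=C(C)[C@H](CC=C(C)C)Cc1c(O)cc(OC)c2c1O[C@H](c1ccc(OC)cc1O)CC2=O | target

**Step count and risks**

Total step count: 17.
Longest linear sequence: 9 steps (steps 5–11, 16, 17 from 10; equally steps 1–4, 9–11, 16, 17 from 1).

Steps most likely to fail:

1. Step 16 (proposed new method). The unmasked alkoxide may undergo retro-aldol fragmentation or β-elimination before it meets the aryne, or the aryl anion may abstract an α-proton instead of transferring the acyl group; either path loses material and erodes the C2 configuration. The fallback uses known chemistry, sets out from 26 and 23 and returns at 32. The keto ester 26 is reduced with the enantiomeric catalyst RuCl[(R,R)-TsDPEN](p-cymene) (HCO2H/Et3N) to methyl (3R)-3-hydroxy-3-[4-methoxy-2-(methoxymethoxy)phenyl]propanoate F1, which is silylated (TIPSOTf, 2,6-lutidine) to the triisopropylsilyl ether F2 and saponified (LiOH, THF/H2O, 0 °C) to the acid F3. The aryne from 23 (CsF, THF, 65 → 100 °C) then inserts into the O–C(acyl) bond of the carboxylate, the known route from arynes and carboxylic acids to ortho-hydroxyaryl ketones; this should give the ketone F4 with the acyl group on C4a and the free phenol on C8a under the same methoxy control. Desilylation (TBAF/AcOH, THF) to the hydroxy ketone F5 and an intramolecular Mitsunobu etherification (PPh3, DIAD, THF, 0 °C) close ring C at O1–C2 with inversion, (R) to (S), to give 32.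

2. Step 8. Metalation may take place on the other flank of the carbamate (between carbamate and methoxy), which would put iodine, and later the side chain, on the wrong carbon. The fallback sets out from 13 and returns at 21. The order of the two electrophiles is exchanged: the first metalation is quenched with TMSCl to give 3-methoxy-5-(methoxymethoxy)-2-(trimethylsilyl)phenyl N-(propan-2-yl)carbamate F6, in which silicon sits on the methoxy flank. A second directed ortho-metalation can then only take the one remaining position ortho to the carbamate, and iodine quench gives the iodide F7, which is coupled with the zinc reagent 17 as in step 9 to give 21.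

3. Step 9. Oxidative addition and transmetalation may be slow at the doubly ortho-substituted iodide, which lets β-hydride elimination and chain walking of the alkylpalladium, or protonolysis of the zinc reagent by the carbamate N–H, compete with coupling. The fallback sets out from 9 and 16 and returns at 18. Iodide 9 is converted by iodine–lithium exchange (t-BuLi, Et2O, −78 °C) and addition of 9-methoxy-9-borabicyclo[3.3.1]nonane into the lithium B-alkyl-B-methoxyborate F8, which is used directly in a B-alkyl Suzuki–Miyaura coupling with 16 (Pd(dppf)Cl2, AsPh3, K3PO4 aq., DMF, 23 °C) to give 18.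

**Further compounds**

F1 | step 16 | methyl (3R)-3-hydroxy-3-[4-methoxy-2-(methoxymethoxy)phenyl]propanoate | O[C@@H](c1ccc(OC)cc1OCOC)CC(=O)OC
F2 | step 16 | methyl (3R)-3-[4-methoxy-2-(methoxymethoxy)phenyl]-3-{[tri(propan-2-yl)silyl]oxy}propanoate | CC(C)[Si](C(C)C)(C(C)C)O[C@@H](c1ccc(OC)cc1OCOC)CC(=O)OC
F3 | step 16 | (3R)-3-[4-methoxy-2-(methoxymethoxy)phenyl]-3-{[tri(propan-2-yl)silyl]oxy}propanoic acid | CC(C)[Si](C(C)C)(C(C)C)O[C@@H](c1ccc(OC)cc1OCOC)CC(=O)O
F4 | step 16 | (3R)-1-{2-hydroxy-6-methoxy-4-(methoxymethoxy)-3-[(2R)-5-methyl-2-(prop-1-en-2-yl)hex-4-en-1-yl]phenyl}-3-[4-methoxy-2-(methoxymethoxy)phenyl]-3-{[tri(propan-2-yl)silyl]oxy}propan-1-one | C=C(C)[C@H](CC=C(C)C)Cc1c(OCOC)cc(OC)c(C(=O)C[C@@H](O[Si](C(C)C)(C(C)C)C(C)C)c2ccc(OC)cc2OCOC)c1O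
F5 | step 16 | (3R)-3-hydroxy-1-{2-hydroxy-6-methoxy-4-(methoxymethoxy)-3-[(2R)-5-methyl-2-(prop-1-en-2-yl)hex-4-en-1-yl]phenyl}-3-[4-methoxy-2-(methoxymethoxy)phenyl]propan-1-one | C=C(C)[C@H](CC=C(C)C)Cc1c(OCOC)cc(OC)c(C(=O)C[C@@H](O)c2ccc(OC)cc2OCOC)c1O
F6 | step 8 | 3-methoxy-5-(methoxymethoxy)-2-(trimethylsilyl)phenyl N-(propan-2-yl)carbamate | COCOc1cc(OC)c([Si](C)(C)C)c(OC(=O)NC(C)C)c1
F7 | step 8 | 2-iodo-5-methoxy-3-(methoxymethoxy)-6-(trimethylsilyl)phenyl N-(propan-2-yl)carbamate | COCOc1cc(OC)c([Si](C)(C)C)c(OC(=O)NC(C)C)c1I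
F8 | step 9 | lithium 9-methoxy-9-[(2S)-5-methyl-2-(prop-1-en-2-yl)hex-4-en-1-yl]-9-boranuidabicyclo[3.3.1]nonane | C=C(C)[C@H](CC=C(C)C)C[B-]1(OC)C2CCCC1CCC2.[Li+]
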